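## Structural features

The target (C28H26O5) is an open-chain bis(bibenzyl) made of four benzene rings. Ring A (3-hydroxyphenyl) is joined by a CH2–CH2 bridge to ring B, a para-disubstituted benzene whose other substituent is a diaryl ether oxygen leading to ring C. Ring C is 1,2,4-trisubstituted: its OH is ortho to the ether oxygen and para to a second CH2–CH2 bridge, which ends at ring D, a catechol with the bridge next to one hydroxyl. There is no stereocentre and no stereogenic double bond, so no configuration has to be controlled. The free catechol oxidizes easily in air under base and should be unveiled last; the diaryl ether tolerates acid and base but is the bond most exposed to strongly reducing metals. The real difficulty is regiochemical: four phenolic oxygens, one C–O bond between ring B and ring C, and above all the contiguous C–OH/C–OH/C–alkyl array of ring D. The plan uses the fact that the two hydroxylated carbons of ring D are adjacent and one of them is bonded to the bridge-bearing carbon. Read as a saturated ring, these are the two ester carbons of a hexanedioate whose C2 carries the bridge, so one C–C bond between them closes ring D with both oxygens in place.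

## Logic of the disconnections

**17 to 16.** The two O–CH3 bonds on ring A and ring C are cut. Methyl ethers are the phenol protection most likely to tolerate sodium metal, and two of the four hydroxyls then never need separate handling. The forward step must cleave aryl methyl ethers without touching the diaryl ether and in the presence of a free catechol.

**16 to 15 to 14.** No skeletal bond is cut; the oxidation level of ring D is lowered twice. The aromatic ring becomes the cyclohexane-1,2-dione 15 (one H2 added back), and 15 becomes the enediol bis-silyl ether 14 (two electrons added back). This turns a 1,2,3-trisubstituted arene into a saturated carbocycle that an acyloin closure can deliver. Forward, the dehydrogenation must stop at the catechol, and the oxidant that makes 15 must prefer the enediol ether to the electron-rich anisole rings.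

**14 to 13.** The ring D bond between the two oxygen-bearing carbons is cut, opening the ring to the 2-substituted adipate 13. Both carbons are oxygenated in 14, so both can be ester carbons, and the bridge already sits on C2 of the chain. The gain is large: ring D and its catechol pattern dissolve into an acyclic diester with no regiochemical question. Forward, electron transfer must go to the two esters only, and ring closure must beat base-mediated condensation.

**13 to 12 to 10 + 11.** 13 is the methanolysis product of 12, so the bond between the ketone carbon and the quaternary carbon is reconnected. 12 is then cut between the quaternary carbon and the bridge CH2, giving bromide 10 and 11. 11 has a single acidic C–H, which guarantees mono-alkylation at the carbon that becomes C2 of the adipate; direct alkylation of an adipate could not offer that. Forward, substitution on the 2-arylethyl bromide must beat elimination to the styrene.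

**10 to 9 to 8 to 4 + 6.** The bromide is traced to alcohol 9. The ring A–ring B bridge is taken back to the stilbene 8, and 8 is cut at the C=C bond into aldehyde 4 and phosphonium salt 6 (ylide 7). Olefination followed by hydrogenation is the standard bibenzyl assembly and the alkene geometry is irrelevant. Forward, the base must be mild enough for the free primary alcohol.

**4 to 2 + 3.** The ring B carbon–oxygen bond of the diaryl ether is cut. The formyl group of 3 that later becomes the bridge also activates the para fluorine for addition–elimination, so no copper, boronic acid or aryl bromide is needed. Forward, the phenoxide of 2 must react in preference to its aliphatic hydroxyl.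

**2 to 1, and 6 to 5.** The alcohol 2 comes from reduction of the carboxyl group of 1, and 6 from quaternization of 5. Both are functional-group changes on purchased materials.

## Other disconnections considered

**Alternative 1:** The cut runs through ring B. Two of its C–C bonds are broken, so the ring is assembled from the diene carbons of methyl coumalate A3 and the two alkyne carbons of the aryl ethynyl ether A2. A2 already carries ring C, its ether oxygen, and ring D as a 2,3-dimethoxyphenyl group. The forward key step is a [4+2] cycloaddition of A3 with A2, followed in the same operation by retro-[4+2] ejection of the lactone bridge, to give the para-aryloxybenzoate A1.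
- In its favour: the polarity match (terminal alkyne carbon of A2 to C6 of A3) predicts the para pattern, aromatization needs no oxidant, and no electron-transfer reagent touches the aryl ethers.
- Against it here: A2 belongs to a hydrolysis-prone class, needs two operations from a phenol, and must survive the heating the cycloaddition requires. The ring it builds is a plain para-phenylene that the chosen plan simply buys. The ester of A1 must still be taken to an aldehyde and joined to 6 by olefination and hydrogenation.
- Comparison: on mechanism the pericyclic step is the equal or the better of the sodium-mediated closure. Ring D arrives as a purchased, fully oxygenated unit, and on that point alternative 1 is the better plan. On structure it spends its key step on the least demanding ring, whereas the chosen plan spends it on the only ring with a difficult substitution pattern. On step economy the two are about equal (an estimated twelve to thirteen operations), because making A2 and elaborating A1 use up what buying ring D saves.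

**Alternative 2:** The cut is the bond from ring D to the bridge carbon. Ring D is carried as 2-iodo-6-methoxyphenol A5 and the bridge as the alkyne of A6; a temporary O–C bond from the ring D oxygen to the far alkyne carbon closes a furan. The forward key step is a one-pot Sonogashira coupling and cyclization (PdCl2(PPh3)2, CuI, Et3N) giving benzofuran A4. The furan C=C must then be saturated and its benzylic C–O bond hydrogenolysed to release the ring D phenol and the CH2–CH2 bridge.
- In its favour: this is among the best-precedented heteroannulations, it is catalytic and convergent, the iodine position fixes the bridge next to oxygen, and ring D's oxygenation is bought.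
- Against it here: the difficulty moves to the unmasking. 2-Arylbenzofurans resist hydrogenation, the C–O hydrogenolysis relies on benzylic activation by ring C, and dissolving-metal alternatives would cleave the diaryl ether. A6 also needs a one-carbon homologation of a ring C aldehyde while ring B needs its own carbonyl for the stilbene, so two carbonyl groups must be staged.
- Comparison: on convergence and on reliability of the key step, alternative 2 is the better plan. Both plans expose the diaryl ether to one reductive operation, so they are equal there. On step economy an estimated ten to eleven operations is slightly better than twelve. Its weak point is the reduction after the key step, whereas the steps after the key step of the chosen plan each have precedent on simple cyclohexane-1,2-diones.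

**Alternative 3:** The cut removes three C–C bonds of ring C. The ring is assembled from 4-(2,3-dimethoxyphenyl)butanal A8, formaldehyde A10 and the aryloxyacetone A9, which carries rings A and B and the ether oxygen. The forward key step is amine-catalysed α-methylenation of A8 with A10, Michael addition of A9 through its aryloxy-bearing carbon, and intramolecular aldol condensation to cyclohexenone A7. Dehydrogenation of A7 to the ring C phenol and demethylation would finish the synthesis.
- In its favour: the diaryl ether C–O bond is made by ordinary O-alkylation of a phenol, the 1,2,4-pattern of ring C emerges in one pot from acyclic pieces, and the cascade is mild.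
- Against it here: A9 has two enolizable positions, and reaction through the methyl group gives a constitutional isomer. The 2-substituted acrolein formed from A8 and A10 is prone to polymerize. A7 holds its aryloxy group on an sp3 carbon next to the ketone, so aromatization by loss of H2 competes with aromatization by loss of the aryloxy group, which would destroy the ether.
- Comparison: on functional-group tolerance the organocatalytic cascade is the equal or the better of sodium in toluene. Its longest linear sequence would be shorter, and on that point alternative 3 is the better plan. On structure the chosen key step has no regiochemical ambiguity and alternative 3 has one. The total step count is comparable.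

Key step: step 9

Remark on the chemistry: 12, 13, 14 and 15 each carry one stereocentre and are made as racemates; that centre becomes an aromatic carbon in step 11 and the target is achiral. The connectivity of 13 and 14 maps onto ring D atom for atom and needs no correction. The design change is in how 13 is assembled: a metal-free ether formation, methyl ethers as the only protecting groups, and no O–H, halide or extra carbonyl left in 13.

## Route

Step 1
Reactants: 1 3-hydroxy-4-methoxyphenylacetic acid
Product: 2 2-(3-hydroxy-4-methoxyphenyl)ethanol
Conditions: BH3·THF (3 equiv), THF, 0 °C to rt; then MeOH, aqueous work-up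
Reagents that add atoms: none
Why: Borane reduction of a carboxylic acid through its acyloxyborane; the phenol only consumes hydride as an aryl borate and is released on work-up, and nothing else in 1 is reducible.

Step 2
Reactants: 2 2-(3-hydroxy-4-methoxyphenyl)ethanol; 3 4-fluorobenzaldehyde
Product: 4 4-[5-(2-hydroxyethyl)-2-methoxyphenoxy]benzaldehyde
Conditions: K2CO3 (2 equiv), DMF, 120 °C, N2
Reagents that add atoms: none
Why: Nucleophilic aromatic substitution (addition–elimination) of the phenoxide at the fluorine-bearing carbon, with the Meisenheimer intermediate stabilized by the para formyl group; carbonate does not deprotonate the aliphatic alcohol, so only the phenol should be arylated.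

Step 3
Reactants: 5 3-methoxybenzyl chloride
Product: 6 (3-methoxybenzyl)triphenylphosphonium chloride
Conditions: PPh3 (1.05 equiv), toluene, reflux
Reagents that add atoms: triphenylphosphine, c1ccc(cc1)P(c1ccccc1)c1ccccc1
Why: SN2 quaternization of the phosphine by a benzylic chloride; the salt should crystallize from toluene.

Step 4
Reactants: 4 4-[5-(2-hydroxyethyl)-2-methoxyphenoxy]benzaldehyde; 6 (3-methoxybenzyl)triphenylphosphonium chloride
Product: 8 2-(4-methoxy-3-{4-[2-(3-methoxyphenyl)ethenyl]phenoxy}phenyl)ethanol (E/Z mixture), via (3-methoxybenzylidene)triphenylphosphorane 7 (not isolated)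
Conditions: K2CO3 (3 equiv), 18-crown-6 (cat.), CH2Cl2, reflux
Reagents that add atoms: none
Why: Wittig olefination with a semi-stabilized benzylic ylide generated by solid carbonate and crown ether, a base too weak to engage the free alcohol; the E/Z mixture is acceptable because the next step removes the double bond.

Step 5
Reactants: 8 2-(4-methoxy-3-{4-[2-(3-methoxyphenyl)ethenyl]phenoxy}phenyl)ethanol (E/Z mixture)
Product: 9 2-(4-methoxy-3-{4-[2-(3-methoxyphenyl)ethyl]phenoxy}phenyl)ethanol
Conditions: H2 (1 atm), 10% Pd/C, EtOAc, rt
Reagents that add atoms: none
Why: Heterogeneous catalytic hydrogenation of a stilbene; both geometric isomers converge on the bibenzyl, and 8 has no benzylic C–O bond or halide that could be hydrogenolysed.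

Step 6
Reactants: 9 2-(4-methoxy-3-{4-[2-(3-methoxyphenyl)ethyl]phenoxy}phenyl)ethanol
Product: 10 4-(2-bromoethyl)-1-methoxy-2-{4-[2-(3-methoxyphenyl)ethyl]phenoxy}benzene
Conditions: CBr4 (1.3 equiv), PPh3 (1.4 equiv), CH2Cl2, 0 °C to rt
Reagents that add atoms: tetrabromomethane, BrC(Br)(Br)Br
Why: Appel reaction; the alkoxyphosphonium ion of the primary alcohol is displaced by bromide in an SN2 step under neutral conditions that leave the ethers alone.

Step 7
Reactants: 10 4-(2-bromoethyl)-1-methoxy-2-{4-[2-(3-methoxyphenyl)ethyl]phenoxy}benzene; 11 methyl 2-oxocyclopentanecarboxylate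
Product: 12 methyl 1-[2-(4-methoxy-3-{4-[2-(3-methoxyphenyl)ethyl]phenoxy}phenyl)ethyl]-2-oxocyclopentane-1-carboxylate (racemic)
Conditions: K2CO3 (2 equiv), NaI (cat.), acetone, reflux
Reagents that add atoms: none
Why: C-alkylation of a β-keto ester enolate (SN2, helped by in-situ iodide exchange); the stabilized, weakly basic enolate should favour substitution over E2, and the single acidic C–H allows one alkylation only, giving a racemic quaternary centre.

Step 8
Reactants: 12 methyl 1-[2-(4-methoxy-3-{4-[2-(3-methoxyphenyl)ethyl]phenoxy}phenyl)ethyl]-2-oxocyclopentane-1-carboxylate (racemic)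
Product: 13 dimethyl 2-[2-(4-methoxy-3-{4-[2-(3-methoxyphenyl)ethyl]phenoxy}phenyl)ethyl]hexanedioate (racemic)
Conditions: NaOMe (0.3 equiv), MeOH, reflux
Reagents that add atoms: methanol, CO
Why: Retro-Dieckmann (retro-Claisen) cleavage; 12 has no proton between its carbonyls, so methoxide adds to the ketone and the adduct fragments to an ester-stabilized carbanion that methanol protonates, and catalytic base in methanol should keep the open diester from re-closing.

Step 9
Reactants: 13 dimethyl 2-[2-(4-methoxy-3-{4-[2-(3-methoxyphenyl)ethyl]phenoxy}phenyl)ethyl]hexanedioate (racemic)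
Product: 14 3-[2-(4-methoxy-3-{4-[2-(3-methoxyphenyl)ethyl]phenoxy}phenyl)ethyl]-1,2-bis(trimethylsilyloxy)cyclohex-1-ene (racemic)
Conditions: Na dispersion (4.4 equiv), Me3SiCl (5 equiv), toluene, reflux, slow addition of 13, argon
Reagents that add atoms: chlorotrimethylsilane, C[Si](C)(C)Cl
Why: This is an acyloin condensation in its silyl-trapping (Rühlmann) form, the standard closure of adipates to 1,2-bis(silyloxy)cyclohexenes. Sodium transfers one electron to each ester carbonyl, and the two ketyl radical anions, held six atoms apart by the chain, couple carbon to carbon; this closes the six-membered ring by radical-anion dimerization between the two ester carbons. The resulting bis-alkoxide sheds both methoxy groups and takes up two more electrons to reach the disodium enediolate, which Me3SiCl silylates on both oxygens while also converting the released NaOMe into MeOSiMe3. No stereocentre is created, because both coupled carbons end up sp2; the one existing centre is racemic, untouched, and flattened in step 11. The selectivity needed is chemoselectivity, not regioselectivity: both new ring carbons become oxygenated, so it is irrelevant which ester reacts first, and the bridge already sits on the neighbouring carbon. Dieckmann closure to a five-membered β-keto ester should be suppressed because methoxide is scavenged as it forms and the medium is non-polar. 13 carries no O–H, halide or other carbonyl, and its aryl methyl and diaryl ethers lack a low-lying acceptor orbital, so they should not compete with the esters for electrons from sodium in toluene.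

Step 10
Reactants: 14 3-[2-(4-methoxy-3-{4-[2-(3-methoxyphenyl)ethyl]phenoxy}phenyl)ethyl]-1,2-bis(trimethylsilyloxy)cyclohex-1-ene (racemic)
Product: 15 3-[2-(4-methoxy-3-{4-[2-(3-methoxyphenyl)ethyl]phenoxy}phenyl)ethyl]cyclohexane-1,2-dione (racemic, in equilibrium with its enol)
Conditions: Br2 (1.0 equiv), CH2Cl2, −78 °C, argon; evaporate
Reagents that add atoms: none
Why: Halogen oxidation of an enediol bis-silyl ether; bromine adds to the very electron-rich tetrasubstituted double bond and two molecules of Me3SiBr are lost to leave the 1,2-diketone, and at −78 °C with one equivalent this should be far faster than bromination of the anisole rings.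

Step 11
Reactants: 15 3-[2-(4-methoxy-3-{4-[2-(3-methoxyphenyl)ethyl]phenoxy}phenyl)ethyl]cyclohexane-1,2-dione (racemic)
Product: 16 3-[2-(4-methoxy-3-{4-[2-(3-methoxyphenyl)ethyl]phenoxy}phenyl)ethyl]benzene-1,2-diol
Conditions: I2 (0.2 equiv), DMSO, 90 °C, argon
Reagents that add atoms: none
Why: Iodine-catalysed dehydrogenative aromatization; the enol is iodinated, loss of HI gives a cyclohexadienone that tautomerizes to the catechol, and DMSO reoxidizes HI to I2; only one H2 equivalent has to be removed and the stereocentre disappears.

Step 12
Reactants: 16 3-[2-(4-methoxy-3-{4-[2-(3-methoxyphenyl)ethyl]phenoxy}phenyl)ethyl]benzene-1,2-diol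
Product: 17 3-[2-(4-hydroxy-3-{4-[2-(3-hydroxyphenyl)ethyl]phenoxy}phenyl)ethyl]benzene-1,2-diol (target, achiral)
Conditions: BBr3 (6 equiv), CH2Cl2, −78 °C to rt; then H2O, argon
Reagents that add atoms: none
Why: Lewis-acid cleavage of aryl methyl ethers (boron coordination, then SN2 attack of bromide on the methyl group); the diaryl ether has no carbon open to SN2 and should survive, and the catechol is held as a cyclic borate until hydrolysis.

## Compound list

1 | 3-hydroxy-4-methoxyphenylacetic acid | COc1ccc(CC(=O)O)cc1O | starting material
2 | 2-(3-hydroxy-4-methoxyphenyl)ethanol | COc1ccc(CCO)cc1O | intermediate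
3 | 4-fluorobenzaldehyde | O=Cc1ccc(F)cc1 | starting material
4 | 4-[5-(2-hydroxyethyl)-2-methoxyphenoxy]benzaldehyde | COc1ccc(CCO)cc1Oc1ccc(C=O)cc1 | intermediate
5 | 3-methoxybenzyl chloride | COc1cccc(CCl)c1 | starting material
6 | (3-methoxybenzyl)triphenylphosphonium chloride | COc1cccc(C[P+](c2ccccc2)(c2ccccc2)c2ccccc2)c1.[Cl-] | intermediate
7 | (3-methoxybenzylidene)triphenylphosphorane (not isolated) | COc1cccc(C=P(c2ccccc2)(c2ccccc2)c2ccccc2)c1 | intermediate
8 | 2-(4-methoxy-3-{4-[2-(3-methoxyphenyl)ethenyl]phenoxy}phenyl)ethanol (E/Z mixture) | COc1cccc(C=Cc2ccc(Oc3cc(CCO)ccc3OC)cc2)c1 | intermediate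
9 | 2-(4-methoxy-3-{4-[2-(3-methoxyphenyl)ethyl]phenoxy}phenyl)ethanol | COc1cccc(CCc2ccc(Oc3cc(CCO)ccc3OC)cc2)c1 | intermediate
10 | 4-(2-bromoethyl)-1-methoxy-2-{4-[2-(3-methoxyphenyl)ethyl]phenoxy}benzene | COc1cccc(CCc2ccc(Oc3cc(CCBr)ccc3OC)cc2)c1 | intermediate
11 | methyl 2-oxocyclopentanecarboxylate | COC(=O)C1CCCC1=O | starting material
12 | methyl 1-[2-(4-methoxy-3-{4-[2-(3-methoxyphenyl)ethyl]phenoxy}phenyl)ethyl]-2-oxocyclopentane-1-carboxylate (racemic) | COC(=O)C1(CCc2ccc(OC)c(Oc3ccc(CCc4cccc(OC)c4)cc3)c2)CCCC1=O | intermediate
13 | dimethyl 2-[2-(4-methoxy-3-{4-[2-(3-methoxyphenyl)ethyl]phenoxy}phenyl)ethyl]hexanedioate (racemic) | COC(=O)CCCC(CCc1ccc(OC)c(Oc2ccc(CCc3cccc(OC)c3)cc2)c1)C(=O)OC | intermediate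
14 | 3-[2-(4-methoxy-3-{4-[2-(3-methoxyphenyl)ethyl]phenoxy}phenyl)ethyl]-1,2-bis(trimethylsilyloxy)cyclohex-1-ene (racemic) | C[Si](C)(C)OC1=C(O[Si](C)(C)C)C(CCc2ccc(OC)c(Oc3ccc(CCc4cccc(OC)c4)cc3)c2)CCC1 | intermediate
15 | 3-[2-(4-methoxy-3-{4-[2-(3-methoxyphenyl)ethyl]phenoxy}phenyl)ethyl]cyclohexane-1,2-dione (racemic) | O=C1CCCC(CCc2ccc(OC)c(Oc3ccc(CCc4cccc(OC)c4)cc3)c2)C1=O | intermediate
16 | 3-[2-(4-methoxy-3-{4-[2-(3-methoxyphenyl)ethyl]phenoxy}phenyl)ethyl]benzene-1,2-diol | COc1cccc(CCc2ccc(Oc3cc(CCc4cccc(O)c4O)ccc3OC)cc2)c1 | intermediate
17 | 3-[2-(4-hydroxy-3-{4-[2-(3-hydroxyphenyl)ethyl]phenoxy}phenyl)ethyl]benzene-1,2-diol | Oc1cccc(CCc2ccc(Oc3cc(CCc4cccc(O)c4O)ccc3O)cc2)c1 | target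

## Step count and least certain steps

Total: 12 steps. Longest linear sequence: 11 steps (steps 1, 2 and 4 to 12); step 3 is a one-step side branch.

**Step 9 (key step).** The most likely failure is electron transfer from sodium into the aryl ethers, leading to reductive cleavage of the diaryl ether or loss of a methyl group. The second risk is base-driven ester condensation or intermolecular coupling if methoxide trapping or dilution is inadequate. The fallback keeps the same ring bond but forms it with a milder one-electron reductant. It sets out from 13: both esters are reduced with i-Bu2AlH (toluene, −78 °C) to 2-[2-(4-methoxy-3-{4-[2-(3-methoxyphenyl)ethyl]phenoxy}phenyl)ethyl]hexanedial F1. F1 is closed by SmI2-mediated pinacol coupling (THF, rt), a reagent that does not reduce aryl ethers, to 3-[2-(4-methoxy-3-{4-[2-(3-methoxyphenyl)ethyl]phenoxy}phenyl)ethyl]cyclohexane-1,2-diol F2 (diastereomer mixture). Double Swern oxidation of F2 ((COCl)2, DMSO, Et3N, −78 °C) returns to the route at 15, bypassing 14 and step 10.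

**Step 10.** Two processes threaten it: electrophilic bromination of ring C or ring A if bromine is in local excess, and premature hydrolysis of the moisture-sensitive enediol ether, which would leave material at the acyloin oxidation level. The fallback sets out from 14 and makes the hydrolysis deliberate. Methanolysis (degassed MeOH, trace HCl) should give the acyloin as two interconverting regioisomers, 2-hydroxy-6-[2-(4-methoxy-3-{4-[2-(3-methoxyphenyl)ethyl]phenoxy}phenyl)ethyl]cyclohexan-1-one F3 and 2-hydroxy-3-[2-(4-methoxy-3-{4-[2-(3-methoxyphenyl)ethyl]phenoxy}phenyl)ethyl]cyclohexan-1-one F4. Both are oxidized with Cu(OAc)2 in aqueous AcOH at 60 °C, a reagent that does not halogenate arenes, and the route is rejoined at 15.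

**Step 11.** Possible failures are over-oxidation of the newly formed catechol, iodination of an electron-rich ring, or stalling before the last tautomerization. The fallback is a stoichiometric bromination–dehydrobromination starting from 15. PhNMe3Br3 (THF, 0 °C) should brominate the enol carbon to give 3-bromo-3-[2-(4-methoxy-3-{4-[2-(3-methoxyphenyl)ethyl]phenoxy}phenyl)ethyl]cyclohexane-1,2-dione F5. LiBr and Li2CO3 in DMF at 110 °C then eliminate HBr, and the resulting enedione tautomerizes to the catechol, rejoining the route at 16.

**Step 2.** The risks are partial arylation of the aliphatic hydroxyl and slow substitution by the hindered ortho-methoxy phenoxide, which would leave the aldehyde exposed to base at high temperature. The fallback replaces addition–elimination by copper catalysis and changes the order of bond formation. 6 is condensed with purchased 4-bromobenzaldehyde (K2CO3, 18-crown-6, CH2Cl2) to 1-bromo-4-[2-(3-methoxyphenyl)ethenyl]benzene F6 (E/Z mixture). F6 is reduced with diimide (TsNHNH2, NaOAc, aqueous THF, reflux), which spares the C–Br bond, to 1-bromo-4-[2-(3-methoxyphenyl)ethyl]benzene F7. Ullmann coupling of F7 with 2 (CuI, picolinic acid, K3PO4, DMSO, 90 °C), a system selective for phenols over aliphatic alcohols, gives 9 directly; the route is rejoined at 9 and steps 4 and 5 are no longer needed.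

## Further compounds

F1 | step 9 | 2-[2-(4-methoxy-3-{4-[2-(3-methoxyphenyl)ethyl]phenoxy}phenyl)ethyl]hexanedial (racemic) | O=CCCCC(CCc1ccc(OC)c(Oc2ccc(CCc3cccc(OC)c3)cc2)c1)C=O
F2 | step 9 | 3-[2-(4-methoxy-3-{4-[2-(3-methoxyphenyl)ethyl]phenoxy}phenyl)ethyl]cyclohexane-1,2-diol (diastereomer mixture) | OC1CCCC(CCc2ccc(OC)c(Oc3ccc(CCc4cccc(OC)c4)cc3)c2)C1O
F3 | step 10 | 2-hydroxy-6-[2-(4-methoxy-3-{4-[2-(3-methoxyphenyl)ethyl]phenoxy}phenyl)ethyl]cyclohexan-1-one (diastereomer mixture) | O=C1C(O)CCCC1CCc1ccc(OC)c(Oc2ccc(CCc3cccc(OC)c3)cc2)c1
F4 | step 10 | 2-hydroxy-3-[2-(4-methoxy-3-{4-[2-(3-methoxyphenyl)ethyl]phenoxy}phenyl)ethyl]cyclohexan-1-one (diastereomer mixture) | O=C1CCCC(CCc2ccc(OC)c(Oc3ccc(CCc4cccc(OC)c4)cc3)c2)C1O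
F5 | step 11 | 3-bromo-3-[2-(4-methoxy-3-{4-[2-(3-methoxyphenyl)ethyl]phenoxy}phenyl)ethyl]cyclohexane-1,2-dione (racemic) | O=C1CCCC(Br)(CCc2ccc(OC)c(Oc3ccc(CCc4cccc(OC)c4)cc3)c2)C1=O
F6 | step 2 | 1-bromo-4-[2-(3-methoxyphenyl)ethenyl]benzene (E/Z mixture) | COc1cccc(C=Cc2ccc(Br)cc2)c1
F7 | step 2 | 1-bromo-4-[2-(3-methoxyphenyl)ethyl]benzene | COc1cccc(CCc2ccc(Br)cc2)c1
A1 | alternative 1 | methyl 4-{5-[2-(2,3-dimethoxyphenyl)ethyl]-2-methoxyphenoxy}benzoate | COC(=O)c1ccc(Oc2cc(CCc3cccc(OC)c3OC)ccc2OC)cc1
A2 | alternative 1 | 4-[2-(2,3-dimethoxyphenyl)ethyl]-2-(ethynyloxy)-1-methoxybenzene | C#COc1cc(CCc2cccc(OC)c2OC)ccc1OC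
A3 | alternative 1 | methyl coumalate (methyl 2-oxo-2H-pyran-5-carboxylate) | COC(=O)C1=COC(=O)C=C1
A4 | alternative 2 | 7-methoxy-2-(4-methoxy-3-{4-[2-(3-methoxyphenyl)ethyl]phenoxy}phenyl)-1-benzofuran | COc1cccc2cc(-c3ccc(OC)c(Oc4ccc(CCc5cccc(OC)c5)cc4)c3)oc12
A5 | alternative 2 | 2-iodo-6-methoxyphenol | COc1cccc(I)c1O
A6 | alternative 2 | 4-ethynyl-1-methoxy-2-{4-[2-(3-methoxyphenyl)ethyl]phenoxy}benzene | C#Cc1ccc(OC)c(Oc2ccc(CCc3cccc(OC)c3)cc2)c1
A7 | alternative 3 | 4-[2-(2,3-dimethoxyphenyl)ethyl]-6-{4-[2-(3-methoxyphenyl)ethyl]phenoxy}cyclohex-2-en-1-one (diastereomer mixture) | O=C1C=CC(CCc2cccc(OC)c2OC)CC1Oc1ccc(CCc2cccc(OC)c2)cc1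
A8 | alternative 3 | 4-(2,3-dimethoxyphenyl)butanal | COc1cccc(CCCC=O)c1OC
A9 | alternative 3 | 1-{4-[2-(3-methoxyphenyl)ethyl]phenoxy}propan-2-one | CC(=O)COc1ccc(CCc2cccc(OC)c2)cc1
A10 | alternative 3 | formaldehyde | C=O
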